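In red, free catalyst and catalyst intermediates A to E together stay at 50 mM, so the speed at which target forms is reckoned here as that sum divided by the time of one turn of the cycle.

| flask | substrate | reagent | free catalyst | time | remark |
|---|---|---|---|---|---|
| red | 0.50 M | 0.600 M | 50 mM | 2.5 h | a closed flask charged with all of it at once and left for 2.5 h |
| ochre | 0.50 M | 0.600 M (fed, over 1.25 h) | 50 mM | 2.5 h | all but reagent at the start; reagent goes in evenly over 1.25 h, the run ends at 2.5 h |
| grey | 0.50 M (fed, over 1.25 h) | 0.600 M | 50 mM | 2.5 h | all but substrate at the start; substrate goes in evenly over 1.25 h, the run ends at 2.5 h |
| violet | 0.50 M | 0.600 M | 50 mM |  | one stirred flow tank at steady state, fed with the mixture as stated, mean residence time 2.5 h |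
- the set-up with the highest amount of target at the outlet or at the end, in percent of the substrate put in ("none" if the first two lie within 2 percentage points) (red / ochre / grey / violet / none)
- amount of target at the outlet or at the end, in percent of the substrate put in, red
- amount of target at the outlet or at the end, in percent of the substrate put in, ochre
- amount of target at the outlet or at the end, in percent of the substrate put in, grey
- amount of target at the outlet or at the end, in percent of the substrate put in, violet
- in percentages every species weighs as the substrate in it: one side product counts as two
- the stated concentrations are those of everything mixed, before any reaction; amounts are the same in each set-up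
- the feed brings no volume worth counting
- run time (red): 2.5 h
    catalyst intermediate D ⇌ catalyst intermediate E (K1 = 0.43, k1 = 0.11 s⁻¹)
    catalyst intermediate E → free catalyst + target (k2 = 0.0099 s⁻¹)
    reagent + catalyst intermediate B ⇌ catalyst intermediate C (K3 = 0.24 M⁻¹, k3 = 0.0078 M⁻¹ s⁻¹)
    substrate + target → side product (k4 = 2.0 × 10⁻⁴ M⁻¹ s⁻¹)
    catalyst intermediate A ⇌ catalyst intermediate B (K5 = 2.9, k5 = 0.058 s⁻¹)
    substrate + free catalyst → catalyst intermediate A (k6 = 0.012 M⁻¹ s⁻¹)
    catalyst intermediate C → by-product + catalyst intermediate D (k7 = 0.44 s⁻¹)

1. One turn is reckoned here at the charge, as a sum of legs. Substrate meets free catalyst in 167 s.

2. Catalyst intermediates A and B form a pre-equilibrium, since their exchange is faster than the capture of B by reagent. With B holding its equilibrium share of the pair, the reagent leg takes 287 s.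

3. Catalyst intermediates D and E exchange faster than E releases target, so the release leg, counted on E's share, takes 336 s. The turnover time is 790 s.

4. The passage time, in which the catalyst at this opening speed turns over the whole substrate charge, is 2.19 h. Target reacting with substrate at the charged [substrate] has a lifetime of 2.78 h. The loss number, passage time divided by lifetime, is 0.790.

5. For red, let [substrate] fall exponentially with the passage time, so that 68.0% of the charge has passed by 2.5 h. Integrating the loss over that passage removes half the loss number times the square of this share, or 18.3%. This reckoning leaves 49.7% as target in red.

The forecast names red as best, with 61.5% for red, 58% for ochre, 59% for grey and 46.5% for violet, holding that “Dosing loses more early rate than it saves in side product”; its red figure is higher than this reckoning.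

The simulation gives red as best, with 60.4% for red, 53.2% for ochre, 54.4% for grey and 43.9% for violet.

Red ends 11 percentage points above the reckoned 49.7%. In red, the half-life of target by its step with substrate alone, substrate as charged, is 1.9 h, shorter than the run of 2.5 h, and it stands beside a reckoned passage time of 2.19 h. In violet, at a mean residence time of 2.5 h, the passage time gives a reckoned passed share of 53.3%. The loss number 0.790, applied to the substrate remaining in violet, then leaves 37.5% as target, and violet stands at 43.9%.

Its constants are assumed; the run is a simulation.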